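The cyclohexene (C1 = methyl-bearing alkene carbon, C2 = alkene CH, C3 = CH carrying the chalcone ring, C4 = aroyl CH, C5 = dihydroxyphenyl CH, C6 = CH2) is cut into two three-carbon pieces. C4–C5–C6 with the aroyl carbonyl is stored in a prochiral 1,3-diarylcyclobutanol, because the carbonyl carbon and C6 are 1,4-related (C6 is a homoenolate-type γ-carbon). C1(Me)=C2–C3(aryl) comes from an aryl propargylic carbonate. One palladium operation opens the cyclobutanol enantioselectively with C6–C1 coupling to an allene, then closes C4–C3 by hydropalladation and enol capture of the π-allyl, setting all three stereocentres.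

Key step: step 10

Remarks: MOM = methoxymethyl; prenyl = 3-methylbut-2-en-1-yl; the ring numbering C1–C6 defined above is used throughout. Assumption: the sense of enantiotopic C–C cleavage in step 10 follows the ligand; if the enantiomer written gives (R) at C5, its antipode is used.

Step 1
Reactants: 1 2,4-dihydroxybenzaldehyde
Product: 2 2,4-bis(methoxymethoxy)benzaldehyde
Conditions: MOMCl (3 equiv), i-Pr2NEt, CH2Cl2, 0 °C to rt
Reagents that add atoms: chloromethyl methyl ether, COCCl
Why: O-alkylation (MOM protection) of both phenols, with excess reagent also covering the hydrogen-bonded ortho phenol.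

Step 2
Reactants: 2 2,4-bis(methoxymethoxy)benzaldehyde
Product: 3 2,4-bis(methoxymethoxy)-1-vinylbenzene
Conditions: Ph3PCH3Br, KOtBu, THF, 0 °C to rt
Reagents that add atoms: methyltriphenylphosphonium bromide, C[P+](c1ccccc1)(c1ccccc1)c1ccccc1.[Br-]
Why: Wittig methylenation of the aryl aldehyde with the non-stabilised ylide.

Step 3
Reactants: 3 2,4-bis(methoxymethoxy)-1-vinylbenzene
Product: 4 2,2-dichloro-3-[2,4-bis(methoxymethoxy)phenyl]cyclobutan-1-one (racemic)
Conditions: Cl3CCOCl, Zn–Cu couple, POCl3, Et2O, rt
Reagents that add atoms: trichloroacetyl chloride, O=C(Cl)C(Cl)(Cl)Cl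
Why: Thermal [2+2] cycloaddition of dichloroketene made in the flask with the electron-rich styrene; the ketene carbonyl carbon bonds to the terminal CH2, which puts the aryl group on C3, and the racemic stereocentre disappears in step 4.

Step 4
Reactants: 4 2,2-dichloro-3-[2,4-bis(methoxymethoxy)phenyl]cyclobutan-1-one
Product: 5 3-[2,4-bis(methoxymethoxy)phenyl]cyclobutan-1-one
Conditions: Zn, NH4Cl, MeOH, rt
Reagents that add atoms: none
Why: Reductive dechlorination of the α,α-dichloroketone by zinc through zinc enolates, under conditions too mild to touch the MOM ethers.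

Step 5
Reactants: 6 1,3-bis(methoxymethoxy)benzene
Product: 8 1,3-bis(methoxymethoxy)-2-(3-methylbut-2-en-1-yl)benzene, via 2-lithio-1,3-bis(methoxymethoxy)benzene 7 (not isolated)
Conditions: n-BuLi, THF, 0 °C; then prenyl bromide, 0 °C to rt
Reagents that add atoms: prenyl bromide, CC(C)=CCBr
Why: Directed ortho-metalation at the position flanked by both MOM ethers, then SN2 alkylation of the aryllithium by the allylic bromide.

Step 6
Reactants: 8 1,3-bis(methoxymethoxy)-2-(3-methylbut-2-en-1-yl)benzene; 5 3-[2,4-bis(methoxymethoxy)phenyl]cyclobutan-1-one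
Product: 10 cis-1-[2,4-bis(methoxymethoxy)-3-(3-methylbut-2-en-1-yl)phenyl]-3-[2,4-bis(methoxymethoxy)phenyl]cyclobutan-1-ol (OH and 3-aryl on the same face, achiral), via 4-lithio-1,3-bis(methoxymethoxy)-2-(3-methylbut-2-en-1-yl)benzene 9 (not isolated)
Conditions: n-BuLi, TMEDA, THF, 0 °C; then 5, −78 °C; H2O
Reagents that add atoms: none
Why: Second directed ortho-metalation (ortho to one MOM ether) and 1,2-addition of the aryllithium to the strained ketone; attack anti to the 3-aryl group should give the cis alcohol, whose two C(OH)–CH2 bonds are enantiotopic.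

Step 7
Reactants: 11 2,4-dihydroxyacetophenone
Product: 12 3-acetyl-2,6-dihydroxybenzaldehyde
Conditions: hexamethylenetetramine, CF3CO2H, 85 °C; then aq. HCl, rt
Reagents that add atoms: hexamethylenetetramine, C1N2CN3CN1CN(C2)C3; water, O
Why: Duff formylation; bond fixation in the chelated o-hydroxyacetophenone should direct the iminium electrophile to the carbon between the two hydroxyl groups, as in 8-formylation of 7-hydroxycoumarins.

Step 8
Reactants: 12 3-acetyl-2,6-dihydroxybenzaldehyde
Product: 13 3-acetyl-2,6-bis(methoxymethoxy)benzaldehyde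
Conditions: MOMCl (4 equiv), i-Pr2NEt, CH2Cl2, reflux
Reagents that add atoms: chloromethyl methyl ether, COCCl
Why: O-alkylation (MOM protection) of the two hydrogen-bonded phenols, forced by excess reagent and heat.

Step 9
Reactants: 13 3-acetyl-2,6-bis(methoxymethoxy)benzaldehyde
Product: 15 1-[3-acetyl-2,6-bis(methoxymethoxy)phenyl]but-2-yn-1-yl methyl carbonate (racemic), via bromomagnesium propargylic alkoxide 14 (not isolated)
Conditions: 1-propynylmagnesium bromide (1.05 equiv), THF, −78 °C; then ClCO2Me, −78 to 0 °C
Reagents that add atoms: 1-propynylmagnesium bromide, CC#C[Mg]Br; methyl chloroformate, COC(=O)Cl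
Why: Chemoselective 1,2-addition of the alkynyl Grignard reagent to the aldehyde (more electrophilic than the conjugated methyl ketone at low temperature) and O-acylation of the magnesium alkoxide in the same flask; the racemic carbinol centre is erased in step 10.

Step 10
Reactants: 10 cis-1-[2,4-bis(methoxymethoxy)-3-(3-methylbut-2-en-1-yl)phenyl]-3-[2,4-bis(methoxymethoxy)phenyl]cyclobutan-1-ol; 15 1-[3-acetyl-2,6-bis(methoxymethoxy)phenyl]but-2-yn-1-yl methyl carbonate
Product: 17 [(3S,4R,5S)-3-[3-acetyl-2,6-bis(methoxymethoxy)phenyl]-5-[2,4-bis(methoxymethoxy)phenyl]-1-methylcyclohex-1-en-4-yl] [2,4-bis(methoxymethoxy)-3-(3-methylbut-2-en-1-yl)phenyl] ketone, via allenyl ketone 16 (not isolated)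
Conditions: Pd2(dba)3·CHCl3 (2.5 mol %), (R)-N,N-dimethyl-1-[(S)-2-(diphenylphosphino)ferrocenyl]ethylamine (6 mol %), toluene, 50 °C; then PhCO2H (20 mol %), 80 °C, same flask
Reagents that add atoms: none
Why: Proposed new method: zerovalent palladium ionises 15 (anti SN2′, loss of CO2) to an allenyl divalent palladium methoxide, which exchanges with 10; strain-driven β-carbon elimination then cleaves one of the two enantiotopic C(OH)–CH2 bonds under ligand control, and reductive elimination joins C6 to C1, giving allene 16 with C5 set as (S) by the catalyst. Benzoic acid then converts the same zerovalent palladium into a hydride that delivers H to the central allene carbon C2, and the enol of the newly released aryl ketone captures the resulting C1–C2–C3 π-allyl at C3. The closest known reactions are the enantioselective ring-opening arylation, vinylation and allenylation of tert-cyclobutanols for the first bond and the palladium-hydride addition of carbon pronucleophiles to allenes and 1,3-dienes with Tsuji–Trost-type capture for the second; their fusion and the use of an unactivated aryl ketone are new. The ring closes in a 6-endo mode on the allyl unit (attack at the distal terminus C3, since the proximal terminus would give a cyclobutane), which also fixes the alkene at C1=C2. C3 and C4 are set by the substrate from C5: the C3 aryl sits syn on the allyl, the enol approaches endo with its oxygen over the allyl cation as in an endo Diels–Alder transition state (C3/C4 cis), allylic strain in the (Z)-enol turns the C5 aryl anti to the enol C=C (C4/C5 trans), and C4 is in addition the thermodynamically preferred epimer. The step needs allene rather than propargyl coupling (palladium sits on the less hindered methyl-bearing terminus), C- over O-allylation (O-allylation is reversible under palladium) and an inert acetyl and prenyl group (only intermolecular or trisubstituted-alkene pathways are open to them).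

Step 11
Reactants: 17 the acetyl cyclohexene from step 10; 2 2,4-bis(methoxymethoxy)benzaldehyde
Product: 18 (E)-1-[3-[(3S,4R,5S)-4-[2,4-bis(methoxymethoxy)-3-(3-methylbut-2-en-1-yl)benzoyl]-5-[2,4-bis(methoxymethoxy)phenyl]-1-methylcyclohex-1-en-3-yl]-2,4-bis(methoxymethoxy)phenyl]-3-[2,4-bis(methoxymethoxy)phenyl]prop-2-en-1-one (octa-MOM ether of the target)
Conditions: KOH, EtOH/THF, rt
Reagents that add atoms: none
Why: Claisen–Schmidt aldol condensation in which only the methyl ketone can condense and dehydrate (E-alkene by E1cB); C4 is the thermodynamically preferred epimer and should survive the base.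

Step 12
Reactants: 18 octa-MOM ether of the target
Product: 19 CNP0186421.2, (E)-1-[3-[(3S,4R,5S)-4-[2,4-dihydroxy-3-(3-methylbut-2-en-1-yl)benzoyl]-5-(2,4-dihydroxyphenyl)-1-methylcyclohex-1-en-3-yl]-2,4-dihydroxyphenyl]-3-(2,4-dihydroxyphenyl)prop-2-en-1-one
Conditions: HCl (cat., 1.25 M in MeOH), MeOH/THF, 35 °C, stopped at full conversion
Reagents that add atoms: none
Why: Acid-catalysed transacetalisation (methanolysis) of the eight MOM ethers under dilute, mild conditions meant to spare the prenyl group and the 2′-hydroxychalcone.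

Compound list
1 | 2,4-dihydroxybenzaldehyde | O=Cc1ccc(O)cc1O | starting material
2 | 2,4-bis(methoxymethoxy)benzaldehyde | O=Cc1ccc(OCOC)cc1OCOC | intermediate
3 | 2,4-bis(methoxymethoxy)-1-vinylbenzene | C=Cc1ccc(OCOC)cc1OCOC | intermediate
4 | 2,2-dichloro-3-[2,4-bis(methoxymethoxy)phenyl]cyclobutan-1-one (racemic) | O=C1CC(c2ccc(OCOC)cc2OCOC)C1(Cl)Cl | intermediate
5 | 3-[2,4-bis(methoxymethoxy)phenyl]cyclobutan-1-one | O=C1CC(c2ccc(OCOC)cc2OCOC)C1 | intermediate
6 | 1,3-bis(methoxymethoxy)benzene | COCOc1cccc(OCOC)c1 | starting material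
7 | 2-lithio-1,3-bis(methoxymethoxy)benzene | [Li]c1c(OCOC)cccc1OCOC | intermediate
8 | 1,3-bis(methoxymethoxy)-2-(3-methylbut-2-en-1-yl)benzene | CC(C)=CCc1c(OCOC)cccc1OCOC | intermediate
9 | 4-lithio-1,3-bis(methoxymethoxy)-2-(3-methylbut-2-en-1-yl)benzene | [Li]c1ccc(OCOC)c(CC=C(C)C)c1OCOC | intermediate
10 | cis-1-[2,4-bis(methoxymethoxy)-3-(3-methylbut-2-en-1-yl)phenyl]-3-[2,4-bis(methoxymethoxy)phenyl]cyclobutan-1-ol (OH cis to 3-aryl, achiral) | O[C@]1(c2ccc(OCOC)c(CC=C(C)C)c2OCOC)C[C@H](c2ccc(OCOC)cc2OCOC)C1 | intermediate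
11 | 2,4-dihydroxyacetophenone | CC(=O)c1ccc(O)cc1O | starting material
12 | 3-acetyl-2,6-dihydroxybenzaldehyde | CC(=O)c1ccc(O)c(C=O)c1O | intermediate
13 | 3-acetyl-2,6-bis(methoxymethoxy)benzaldehyde | CC(=O)c1ccc(OCOC)c(C=O)c1OCOC | intermediate
14 | bromomagnesium 1-[3-acetyl-2,6-bis(methoxymethoxy)phenyl]but-2-yn-1-olate (racemic) | CC#CC(O[Mg]Br)c1c(OCOC)ccc(C(C)=O)c1OCOC | intermediate
15 | 1-[3-acetyl-2,6-bis(methoxymethoxy)phenyl]but-2-yn-1-yl methyl carbonate (racemic) | CC#CC(OC(=O)OC)c1c(OCOC)ccc(C(C)=O)c1OCOC | intermediate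
16 | (3S)-7-[3-acetyl-2,6-bis(methoxymethoxy)phenyl]-1-[2,4-bis(methoxymethoxy)-3-(3-methylbut-2-en-1-yl)phenyl]-3-[2,4-bis(methoxymethoxy)phenyl]-5-methylhepta-5,6-dien-1-one (allene axis unassigned) | CC(C)=CCc1c(OCOC)ccc(C(=O)C[C@H](CC(C)=C=Cc2c(OCOC)ccc(C(C)=O)c2OCOC)c2ccc(OCOC)cc2OCOC)c1OCOC | intermediate
17 | [(3S,4R,5S)-3-[3-acetyl-2,6-bis(methoxymethoxy)phenyl]-5-[2,4-bis(methoxymethoxy)phenyl]-1-methylcyclohex-1-en-4-yl] [2,4-bis(methoxymethoxy)-3-(3-methylbut-2-en-1-yl)phenyl] ketone (aroyl cis to the C3 aryl, trans to the C5 aryl) | CC(C)=CCc1c(OCOC)ccc(C(=O)[C@H]2[C@@H](c3c(OCOC)ccc(C(C)=O)c3OCOC)C=C(C)C[C@@H]2c2ccc(OCOC)cc2OCOC)c1OCOC | intermediate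
18 | octa-MOM ether of the target, (E)-chalcone, (3S,4R,5S) | CC(C)=CCc1c(OCOC)ccc(C(=O)[C@H]2[C@@H](c3c(OCOC)ccc(C(=O)/C=C/c4ccc(OCOC)cc4OCOC)c3OCOC)C=C(C)C[C@@H]2c2ccc(OCOC)cc2OCOC)c1OCOC | intermediate
19 | CNP0186421.2, (E)-chalcone, (3S,4R,5S) | CC(C)=CCc1c(O)ccc(C(=O)[C@H]2[C@@H](c3c(O)ccc(C(=O)/C=C/c4ccc(O)cc4O)c3O)C=C(C)C[C@@H]2c2ccc(O)cc2O)c1O | target

Total step count: 12. Longest linear sequence: 8 steps (1, 2, 3, 4, 6, 10, 11, 12).

Steps most likely to fail

Step 10 (Proposed new method). The ring closure may show poor endo/exo facial selectivity and deliver the C3 epimer (all-trans ring). The cascade may also stall at allene 16, lose alkylpalladium to β-hydride elimination before coupling, or let palladium hydride move the ring alkene. The fallback uses known chemistry in two isolated operations; it sets out from 13 and 10 and returns at 17. Wittig olefination of 13 with (2-bromoallyl)triphenylphosphonium bromide and NaHMDS, followed by iodine-catalysed equilibration, should give the bromodiene (E)-1-[3-(3-bromobuta-1,3-dien-1-yl)-2,4-bis(methoxymethoxy)phenyl]ethanone F1. The established enantioselective ring-opening vinylation of the cyclobutanol 10 with F1 (Pd(OAc)2, the same ferrocenyl P,N ligand, Cs2CO3, toluene, 50 °C) should then give the isolable (3S)-dienyl ketone F2, which already contains the C6–C1 bond. The known nickel-hydride hydroalkylation of aryl 1,3-dienes by simple ketones (Ni(cod)2, DTBM-SEGPHOS, KOtBu cat., EtOH) is then applied intramolecularly to close C4–C3 and give 17. The chiral bisphosphine on nickel adds catalyst control over the C3 configuration, and either ligand enantiomer can be tried for the matched case.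

Step 12. The acid may cyclise the prenyl chain onto the neighbouring phenol (chroman formation) or close the 2′-hydroxychalcone to a flavanone before all eight acetals are cleaved. The fallback replaces protic acetal methanolysis by silyl transfer; it sets out from 18 and returns at 19. Treatment of 18 with TMSOTf and 2,2′-bipyridyl in CH2Cl2 at 0 °C should exchange each aryl MOM ether for a trimethylsilyl ether, giving the octakis(trimethylsilyl) ether of the target F3 without any free protic acid. Stirring F3 with water buffered near pH 6 then hydrolyses the silyl ethers to 19.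

Step 7. Formylation may occur para to the chelated hydroxyl (C5 of the acetophenone) instead of between the two hydroxyls, or proceed with low conversion. The fallback builds the same ring by directed metalation; it sets out from 6 through its lithio derivative 7 and returns at 13, bypassing 11 and 12. Quenching 7 with DMF should give 2,6-bis(methoxymethoxy)benzaldehyde F4. NBS in MeCN should brominate the only activated position to give 3-bromo-2,6-bis(methoxymethoxy)benzaldehyde F5. Stille coupling of F5 with tributyl(1-ethoxyvinyl)stannane (Pd(PPh3)4, toluene, 90 °C) should give 3-(1-ethoxyvinyl)-2,6-bis(methoxymethoxy)benzaldehyde F6. Mild hydrolysis of the enol ether (oxalic acid, wet THF) then gives 13.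

Further compounds
F1 | step 10 | (E)-1-[3-(3-bromobuta-1,3-dien-1-yl)-2,4-bis(methoxymethoxy)phenyl]ethanone | CC(=O)c1ccc(OCOC)c(/C=C/C(Br)=C)c1OCOC
F2 | step 10 | (3S,6E)-7-[3-acetyl-2,6-bis(methoxymethoxy)phenyl]-1-[2,4-bis(methoxymethoxy)-3-(3-methylbut-2-en-1-yl)phenyl]-3-[2,4-bis(methoxymethoxy)phenyl]-5-methylidenehept-6-en-1-one | CC(C)=CCc1c(OCOC)ccc(C(=O)C[C@H](CC(=C)/C=C/c2c(OCOC)ccc(C(C)=O)c2OCOC)c2ccc(OCOC)cc2OCOC)c1OCOC
F3 | step 12 | octakis(trimethylsilyl) ether of the target, (E)-chalcone, (3S,4R,5S) | CC(C)=CCc1c(O[Si](C)(C)C)ccc(C(=O)[C@H]2[C@@H](c3c(O[Si](C)(C)C)ccc(C(=O)/C=C/c4ccc(O[Si](C)(C)C)cc4O[Si](C)(C)C)c3O[Si](C)(C)C)C=C(C)C[C@@H]2c2ccc(O[Si](C)(C)C)cc2O[Si](C)(C)C)c1O[Si](C)(C)C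
F4 | step 7 | 2,6-bis(methoxymethoxy)benzaldehyde | COCOc1cccc(OCOC)c1C=O
F5 | step 7 | 3-bromo-2,6-bis(methoxymethoxy)benzaldehyde | COCOc1ccc(Br)c(OCOC)c1C=O
F6 | step 7 | 3-(1-ethoxyvinyl)-2,6-bis(methoxymethoxy)benzaldehyde | C=C(OCC)c1ccc(OCOC)c(C=O)c1OCOC
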